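## Analysis of the target

Eudesmane numbering is used: C1 ketone, C2 and C5 bridgeheads, C3=C4 with the C15 methyl on C4, C6 bearing the lactone oxygen, C10 quaternary with the C14 methyl, C11 with the C13 methyl, C12 lactone carbonyl. C1′ is the bridge CH2 on C5, C2′ the bridge CH on C2, C3′ the alkene carbon on C2′.

- **Ring system.** Target 17 is a 12,6α-eudesmanolide whose ring A is bridged from C5 to C2 by C1′–C2′. C2, C3, C4, C5, C1, C10, C1′ and C2′ form a bicyclo[2.2.2]oct-5-en-2-one, fused through C5–C10 to ring B and through C6–C7 to a trans γ-lactone.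
- **Stereocentres.** There are seven. C6, C7, C10 and C11 have exactly the configuration of α-santonin 1 (6α-oxygen, 7α-hydrogen, 10β-methyl, 11S).
- **New centres.** C5 and C2 are tied together by the bridge, which lies on the α face, anti to the C10 methyl and syn to the C6 oxygen. C2′ carries the 6-methylhepta-1,5-dien-2-yl group syn to the C3=C4 bridge.
- **Sensitive groups.** The β,γ-unsaturated ketone conjugates easily before bridging. The lactone has an epimerisable C11. The 1,5-diene side chain is prone to cation–olefin chemistry, so no strong acid may be used once it is in place.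
- **Difficulty.** C5 and C10 are adjacent quaternary carbons, C5 is a bridgehead next to the C6 stereocentre, and the bridge must be put on one face with C2′ controlled.
- **Feature used.** O6 and C1′ are cis across the C5–C6 bond. A two-atom acetal tether on O6 can therefore hand C1′ (with C2′ at the aldehyde level) to C5 of a ring A 1-oxo-2,4-dienone. The C12 carbonyl can later take O6 back as the lactone and release that aldehyde.

## Retrosynthetic reasoning

**C2–C2′.** The last bond made is C2–C2′. Cutting it opens the bicyclooctenone to a ring A β,γ-enone whose C5 arm ends in an allylic electrophile, the tert-butyl carbonate 16. C2 is the α-carbon of the extended enolate of the C1 ketone, and the 2-substituted allyl unit needed on C2′ is the 1,1-disubstituted alkene of the side chain. Forward, a zerovalent palladium catalyst must ionise the carbonate, the released alkoxide must form the dienolate, and C2 must attack the substituted allyl terminus on the α face. The tether allows only this six-membered closure; O-alkylation would put an enol ether double bond at a bridgehead.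

**C2′–C3′.** Carbonate 16 comes from alcohol 15, which is cut between C2′ and C3′ into aldehyde 11 and alkenyl triflate 14. The triflate is made from ketone 12 through enolate 13. The whole C8 side chain arrives in one piece. The coupling must pick the aldehyde over the C1 ketone and the lactone, which a chromium-mediated alkenylation does. The carbinol configuration in 15 is irrelevant because the allyl faces interconvert at the palladium stage.

**Unveiling of aldehyde and lactone.** Aldehyde 11 is traced to the cyclic ethyl acetal 9 through lactol 10. Hydrolysis frees O6, which is acylated by the C12 N-methoxy-N-methylamide. The lactone of 17 is thus restored and the C2′ aldehyde is left open in one operation. This is why C12 is carried as an amide: no redox steps at C12 and no protecting group on O6 are needed.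

**C5–C1′ (key disconnection).** Acetal 9 is cut at C5–C1′ to bromoacetal 8. The bond is made from O6 because O6 is the only handle on the α face next to C5, and a radical is used because C5 is fully substituted and flanked by quaternary C10. Forward, the primary radical must add 5-exo to the δ-carbon of the dienone, and the tether fixes the face.

**Tether and lactone opening.** Bromoacetal 8 comes from hydroxy amide 6 and ethyl vinyl ether 7. Amide 6 comes from dienone lactone 5 by aminolysis, which opens the lactone without touching the dienone, as a hydride reduction would not.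

**Ring A transposition.** Dienone 5 is traced through dienol 4, hydrazone 3 and epoxy ketone 2 to α-santonin 1. Santonin has its carbonyl at C3 in a cross-conjugated dienone, whereas the radical acceptor needs the carbonyl at C1 and the linear 2,4-dienone. Epoxidation at C1=C2, reductive transposition and oxidation achieve this and keep C6, C7, C10 and C11.

## Alternatives that were turned down

**Alternative 1:** The disconnection is C9–C10, leading back to phenol A2, a 2,4-dimethylphenol carrying the γ-lactone and a 2-iodoethyl chain. Forward, KOt-Bu would form the phenolate and its ortho carbon C10 would displace the primary iodide, closing ring B and dearomatising ring A to dienone A1, which is the same structure as 5.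
- For: the quaternary C10 and the linear dienone appear together under non-oxidative conditions. The route is independent of the chiral pool and open to analogues; on that point it is stronger.
- Against: the C10 configuration rests on induction from C6 and C7 in a forming ring, and O- versus C-alkylation is open. A2 needs a de novo synthesis of three contiguous stereocentres. A1 still lacks the bridge.
- Comparison: the chosen route reaches the same dienone in three steps from 1 with four stereocentres fixed, and spends its effort on the bridge.

**Alternative 2:** The disconnection cuts C5–C10 and C2–C1 together, with a nitro group standing in for the C1 oxygen. The precursor is the carvone-derived cyclohexadiene A4 with a tethered (E)-nitroalkene. Forward, heating would bring the diene C5=C4–C3=C2 across the nitroalkene to give the nitro tetracycle A3, and a Nef reaction would follow.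
- For: two bonds, two rings and the bridgehead centres form at once. C2′ comes from carvone and is fixed before cyclisation, so the C2′ question of step 11 does not arise; on that point it is stronger.
- Against: the cycloaddition must create the adjacent quaternary C5 and C10 from a trisubstituted nitroalkene and a fully substituted diene terminus. The heat needed invites 1,5-hydrogen shifts in the cyclohexadiene. The C10 configuration depends on tether conformation. The Nef step must work at a carbon between C10 and a bridgehead. A4 is long to assemble.
- Comparison: it is more convergent on paper but longer overall, with its main risk in a step that has no simple rescue. The chosen route takes four centres from 1 and sets C5 by a tether.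

**Alternative 3:** The disconnection is transannular C5–C10, leading back to the 1,10-epoxygermacranolide A6. Forward, BF3·OEt2 would open the epoxide, C4=C5 would attack C10, and proton loss from C3 would give hydroxy eudesmenolide A5.
- For: the closure is stereospecific and places oxygen at C1 directly, where the chosen route needs steps 1 to 3; on that point it is stronger.
- Against: A6 needs a much less available germacranolide or a ten-membered ring synthesis. Proton loss can also go to the exocyclic position. A5 has hydrogen at C5, because the closure consumes the C4=C5 alkene, so C1 would have to be oxidised and C4–C5 unsaturated again to reach A1 before any bridge can be attached.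
- Comparison: it ends earlier than compound 5, which the chosen route has after three steps.

Key step: step 6

## Route

Remark: the acetal carbon in 8, 9 and 10 and the carbinol carbon C2′ in 15 and 16 form as epimer mixtures that converge, so these centres are left undefined in the SMILES.

Step 1
Reactants: 1 α-santonin
Product: 2 1α,2α-epoxy-α-santonin
Conditions: t-BuOOH, Triton B (cat.), THF, 0 °C to rt
Reagents that add atoms: tert-butyl hydroperoxide, CC(C)(C)OO
Why: Weitz–Scheffer nucleophilic epoxidation; the hydroperoxide anion adds to C1, the β-carbon of the less substituted enone, not to the fully substituted C5, and approaches anti to the C10 methyl, so the α-epoxide should form while the catalytic base leaves the lactone closed.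

Step 2
Reactants: 2 1α,2α-epoxy-α-santonin
Product: 4 (11S)-1α-hydroxyeudesma-2,4-dien-12,6α-olide, via C3 hydrazone 3 (not isolated)
Conditions: N2H4·H2O, AcOH (cat.), MeOH, 0 °C to rt
Reagents that add atoms: none
Why: Wharton transposition; hydrazone 3 opens the epoxide and loses N2, leaving hydrogen at C3, the C2=C3 alkene and the C1 alcohol with the epoxide C1–O bond retained, and a short reaction at low temperature should spare the hindered α-branched lactone from hydrazinolysis.

Step 3
Reactants: 4 (11S)-1α-hydroxyeudesma-2,4-dien-12,6α-olide
Product: 5 (11S)-1-oxoeudesma-2,4-dien-12,6α-olide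
Conditions: Dess–Martin periodinane, CH2Cl2, 0 °C to rt
Reagents that add atoms: none
Why: Dess–Martin oxidation of a secondary allylic alcohol under near-neutral conditions; quaternary C10 blocks tautomerisation to a phenol and the substituted C4/C5 end of the diene slows dimerisation.

Step 4
Reactants: 5 (11S)-1-oxoeudesma-2,4-dien-12,6α-olide
Product: 6 (11S)-6α-hydroxy-N-methoxy-N-methyl-1-oxoeudesma-2,4-dien-12-amide
Conditions: MeNH(OMe)·HCl, AlMe3, CH2Cl2, 0 °C to rt; aq. potassium sodium tartrate work-up; crude product used at once
Reagents that add atoms: N,O-dimethylhydroxylamine hydrochloride, CNOC.Cl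
Why: Aluminium-amide aminolysis of a lactone (Weinreb amide formation); the chloro(methyl)aluminium amide made in the flask attacks the lactone carbonyl and should leave the hindered, conjugated C1 ketone alone, C6, C7 and C11 are untouched, and the hydroxy amide is capped in step 5 before it can close again.

Step 5
Reactants: 6 (11S)-6α-hydroxy-N-methoxy-N-methyl-1-oxoeudesma-2,4-dien-12-amide; 7 ethyl vinyl ether
Product: 8 (11S)-6α-(2-bromo-1-ethoxyethoxy)-N-methoxy-N-methyl-1-oxoeudesma-2,4-dien-12-amide
Conditions: NBS, ethyl vinyl ether (excess), CH2Cl2, −40 to 0 °C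
Reagents that add atoms: N-bromosuccinimide, O=C1CCC(=O)N1Br
Why: Ueno–Stork bromoacetalisation; bromination of the enol ether gives an α-bromo oxocarbenium ion that the C6 hydroxyl traps, the medium stays near neutral, the electron-poor dienone alkenes do not compete for the bromine source, and the new acetal centre needs no control.

Step 6
Reactants: 8 (11S)-6α-(2-bromo-1-ethoxyethoxy)-N-methoxy-N-methyl-1-oxoeudesma-2,4-dien-12-amide
Product: 9 (11S)-2′-ethoxy-6α,2′-epoxy-5α-ethyl-N-methoxy-N-methyl-1-oxoeudesm-3-en-12-amide (cis-fused 2-ethoxytetrahydrofuran over C5 and O6)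
Conditions: Bu3SnH (slow addition), AIBN (cat.), PhH, 80 °C, high dilution
Reagents that add atoms: none
Why: The tributyltin radical abstracts bromine from either acetal epimer of 8, and the primary, nucleophilic dialkoxyethyl radical adds to C5, the δ-carbon of the electron-poor 1-oxo-2,4-dienone; the new radical is delocalised over C4, C2 and the carbonyl oxygen and takes hydrogen from Bu3SnH at the unhindered C2, which leaves the C3=C4 alkene and carries the chain. The closest known reaction type is the Ueno–Stork haloacetal radical cyclisation, run here as a radical 1,6-conjugate addition that creates a quaternary carbon. The one ring closed is the 2-ethoxytetrahydrofuran (O6, C2′, C1′, C5, C6), formed in the 5-exo-trig mode with respect to the C4=C5 bond. The one new stereocentre is C5, and the tether controls it: a two-atom link from the α oxygen on C6 reaches only the α face of C5, so the ring is cis-fused and C1′ ends anti to the C10 methyl, as in 17. The step needs regioselectivity for C5 over C4 and cyclisation over direct reduction of the radical; attack at C4 would be 6-endo and give an unconjugated tertiary radical, whereas attack at C5 is 5-exo and gives the stabilised one, and slow addition of Bu3SnH at high dilution keeps the hydride concentration low. An early transition state lets the radical tolerate the crowding at C5 next to quaternary C10. If hydrogen goes to C4 instead, the conjugated isomer F6 results, and deconjugative protonation of its dienolate returns it to 9.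

Step 7
Reactants: 9 (11S)-2′-ethoxy-6α,2′-epoxy-5α-ethyl-N-methoxy-N-methyl-1-oxoeudesm-3-en-12-amide
Product: 11 (11S)-1-oxo-5α-(2-oxoethyl)eudesm-3-en-12,6α-olide, via lactol 10 (not isolated)
Conditions: 1 M HCl (aq), THF, rt
Reagents that add atoms: water, O
Why: Acetal hydrolysis followed by acid-promoted lactonisation of a γ-hydroxy N-methoxy-N-methylamide; lactol 10 opens reversibly, its C6 hydroxyl is acylated by the C12 amide with loss of the amine, and the trans lactone of the target forms while the C2′ aldehyde is left free; no stereocentre is touched and 11S is the stable configuration in this lactone.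

Step 8
Reactants: 12 6-methylhept-5-en-2-one
Product: 14 6-methylhepta-1,5-dien-2-yl trifluoromethanesulfonate, via lithium enolate 13 (not isolated)
Conditions: LiN(i-Pr)2, THF, −78 °C; then PhNTf2, −78 °C to rt
Reagents that add atoms: N-phenylbis(trifluoromethanesulfonimide), O=S(=O)(N(c1ccccc1)S(=O)(=O)C(F)(F)F)C(F)(F)F
Why: Kinetic deprotonation of a methyl ketone at the methyl group gives the terminal enolate 13, and O-sulfonylation gives the 2-substituted alkenyl triflate; the trisubstituted alkene is inert.

Step 9
Reactants: 11 (11S)-1-oxo-5α-(2-oxoethyl)eudesm-3-en-12,6α-olide; 14 6-methylhepta-1,5-dien-2-yl trifluoromethanesulfonate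
Product: 15 (11S)-5α-(2-hydroxy-7-methyl-3-methylideneoct-6-en-1-yl)-1-oxoeudesm-3-en-12,6α-olide
Conditions: CrCl2, NiCl2 (cat.), DMF, rt
Reagents that add atoms: none
Why: Nozaki–Hiyama–Kishi coupling; nickel activates the alkenyl triflate and the alkenylchromium species adds to the aldehyde but not to the hindered C1 ketone or the lactone, the non-basic medium avoids enolisation of the keto aldehyde, and the C2′ carbinol centre may form as a mixture because step 11 erases it.

Step 10
Reactants: 15 (11S)-5α-(2-hydroxy-7-methyl-3-methylideneoct-6-en-1-yl)-1-oxoeudesm-3-en-12,6α-olide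
Product: 16 tert-butyl carbonate of 15 at the C2′ oxygen
Conditions: Boc2O, DMAP (cat.), CH2Cl2, rt
Reagents that add atoms: di-tert-butyl dicarbonate, CC(C)(C)OC(=O)OC(=O)OC(C)(C)C
Why: DMAP-catalysed O-acylation of the secondary allylic alcohol under conditions too mild to enolise the ketone; the tert-butyl carbonate is chosen so that ionisation later releases tert-butoxide, a base that does not open the lactone.

Step 11
Reactants: 16 tert-butyl carbonate of 15 at the C2′ oxygen
Product: 17 CNP0385704.3, (11S)-2α,5α-[2-(6-methylhepta-1,5-dien-2-yl)ethano]-1-oxoeudesm-3-en-12,6α-olide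
Conditions: Pd(PPh3)4 (cat.), THF, 60 °C
Reagents that add atoms: none
Why: Intramolecular Tsuji–Trost allylic alkylation; zerovalent palladium ionises the carbonate to a 2-substituted π-allyl complex, CO2 is lost, and the tert-butoxide formed deprotonates C2 to the extended dienolate, whose α-carbon attacks the C2′ terminus on the α face to close the bicyclo[2.2.2]octenone. Attack at the CH2 terminus would need an eight-membered bridged ring and O-alkylation a bridgehead enol ether; the allyl faces interconvert through the unsubstituted terminus, so both carbinol epimers converge, and C2′ is set by the transition state in which the allyl unit lies over the C3=C4 side, away from the metal-bound enolate oxygen, which is the arrangement of the target, while C2 follows from the α bridge.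

## Compound list

1 | α-santonin, (11S)-3-oxoeudesma-1,4-dien-12,6α-olide | O=C1C=C[C@]2(C)CC[C@H]3[C@H](C)C(=O)O[C@@H]3C2=C1C | starting material
2 | 1α,2α-epoxy-α-santonin | O=C1[C@@H]2O[C@@H]2[C@]3(C)CC[C@H]4[C@H](C)C(=O)O[C@@H]4C3=C1C | intermediate
3 | C3 hydrazone of 2 | NN=C1[C@@H]2O[C@@H]2[C@]3(C)CC[C@H]4[C@H](C)C(=O)O[C@@H]4C3=C1C | intermediate
4 | (11S)-1α-hydroxyeudesma-2,4-dien-12,6α-olide | O[C@H]1C=CC(C)=C2[C@H]3OC(=O)[C@@H](C)[C@@H]3CC[C@@]12C | intermediate
5 | (11S)-1-oxoeudesma-2,4-dien-12,6α-olide | O=C1C=CC(C)=C2[C@H]3OC(=O)[C@@H](C)[C@@H]3CC[C@@]12C | intermediate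
6 | (11S)-6α-hydroxy-N-methoxy-N-methyl-1-oxoeudesma-2,4-dien-12-amide | O[C@@H]1C2=C(C)C=CC(=O)[C@]2(C)CC[C@H]1[C@H](C)C(=O)N(C)OC | intermediate
7 | ethyl vinyl ether | C=COCC | starting material
8 | (11S)-6α-(2-bromo-1-ethoxyethoxy)-N-methoxy-N-methyl-1-oxoeudesma-2,4-dien-12-amide, both acetal epimers | CCOC(CBr)O[C@@H]1C2=C(C)C=CC(=O)[C@]2(C)CC[C@H]1[C@H](C)C(=O)N(C)OC | intermediate
9 | (11S)-2′-ethoxy-6α,2′-epoxy-5α-ethyl-N-methoxy-N-methyl-1-oxoeudesm-3-en-12-amide, both acetal epimers | CCOC1C[C@]23C(C)=CCC(=O)[C@]2(C)CC[C@@H]([C@H](C)C(=O)N(C)OC)[C@@H]3O1 | intermediate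
10 | lactol, the 2′-hydroxy analogue of 9 | OC1C[C@]23C(C)=CCC(=O)[C@]2(C)CC[C@@H]([C@H](C)C(=O)N(C)OC)[C@@H]3O1 | intermediate
11 | (11S)-1-oxo-5α-(2-oxoethyl)eudesm-3-en-12,6α-olide | O=CC[C@]12C(C)=CCC(=O)[C@]1(C)CC[C@H]1[C@H](C)C(=O)O[C@@H]12 | intermediate
12 | 6-methylhept-5-en-2-one | CC(=O)CCC=C(C)C | starting material
13 | lithium 6-methylhepta-1,5-dien-2-olate | [Li+].[O-]C(=C)CCC=C(C)C | intermediate
14 | 6-methylhepta-1,5-dien-2-yl trifluoromethanesulfonate | C=C(CCC=C(C)C)OS(=O)(=O)C(F)(F)F | intermediate
15 | (11S)-5α-(2-hydroxy-7-methyl-3-methylideneoct-6-en-1-yl)-1-oxoeudesm-3-en-12,6α-olide, both C2′ epimers | C=C(CCC=C(C)C)C(O)C[C@]12C(C)=CCC(=O)[C@]1(C)CC[C@H]1[C@H](C)C(=O)O[C@@H]12 | intermediate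
16 | tert-butyl carbonate of 15 at the C2′ oxygen | C=C(CCC=C(C)C)C(OC(=O)OC(C)(C)C)C[C@]12C(C)=CCC(=O)[C@]1(C)CC[C@H]1[C@H](C)C(=O)O[C@@H]12 | intermediate
17 | CNP0385704.3 | C=C(CCC=C(C)C)[C@@H]1C[C@]23C(C)=C[C@H]1C(=O)[C@]2(C)CC[C@H]1[C@H](C)C(=O)O[C@@H]13 | target

## Step count and least certain steps

Total step count: 11. Longest linear sequence: 10 steps (steps 1 to 7 and 9 to 11, from 1 to 17).

**Step 6 (key step).** The primary radical may take hydrogen from the tin hydride before it adds to the crowded, fully substituted C5, or the linear dienone may be consumed by tin radical addition and conjugate reduction at 80 °C. The fallback runs the same tethered cyclisation on the sturdier cross-conjugated dienone, where C5 is an ordinary enone β-carbon, and transposes ring A afterwards. It sets out from 1 and returns at 9.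
- Compound 1 would be opened as in step 4 to (11S)-6α-hydroxy-N-methoxy-N-methyl-3-oxoeudesma-1,4-dien-12-amide F1.
- NBS and 7 would give its 6-O-(2-bromo-1-ethoxyethyl) acetal F2.
- Bu3SnH and AIBN would close the tetrahydrofuran by 5-exo attack on C5, giving the 3-oxoeudesm-1-ene acetal F3 with hydrogen at C4.
- t-BuOOH with Triton B would give the 1,2-epoxy-3-ketone F4.
- Hydrazine hydrate with acetic acid (Wharton) would give the 1-hydroxyeudesm-2-ene acetal F5.
- Dess–Martin periodinane would give the 1-oxoeudesm-2-ene acetal F6.
- Deprotonation of F6 at C4 with KOt-Bu in THF/t-BuOH and kinetic protonation of the dienolate at C2 with acetic acid at −78 °C would give 9.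

**Step 11.** The facial discrimination that sets C2′ rests on a modest steric preference and may be poor. The π-allyl intermediate may also lose a β-hydrogen to give a diene, or the in situ base may not enolise the ketone fast enough. The fallback abandons the stepwise closure for a thermal Diels–Alder reaction. It sets out from 5 and returns at 17. Heating 5 with myrcene (C=CC(=C)CCC=C(C)C) in toluene in a sealed tube with a radical inhibitor would use the dienone as the diene and the monosubstituted alkene of the triene as dienophile. Approach anti to the C10 methyl, the endo orientation and ortho regiochemistry would form C5–C1′ and C2–C2′ together. No new compound arises on this path (F0). Its own weakness is that myrcene can also react as the diene.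

**Step 4.** The γ-hydroxy amide may close back to lactone 5 before it is capped, and the Lewis acidic aluminium amide may attack or rearrange the linear dienone. The fallback opens the lactone before the dienone exists. It sets out from 4 and returns at 8.
- TESCl and imidazole in DMF would give the 1α-triethylsilyl ether of 4, F7.
- The same aminolysis would give the 6α-hydroxy N-methoxy-N-methylamide F8.
- NBS with excess 7, so that the enol ether outcompetes the diene for bromine, would give the bromoacetal F9.
- TBAF buffered with AcOH in THF at 0 °C would give the 1α-hydroxy bromoacetal F10.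
- Dess–Martin periodinane would give 8.

**Step 7.** Under aqueous acid the enol of the C1 ketone may add to the freed aldehyde in an intramolecular aldol closure, or lactonisation may stall at the lactol. The fallback keeps the aldehyde masked while the lactone forms. It sets out from 9 and returns at 11.
- Propane-1,3-dithiol and BF3·OEt2 in CH2Cl2 at −20 °C would open the cyclic acetal to the 5α-(1,3-dithian-2-ylmethyl) 6α-hydroxy amide F11.
- TsOH in CH2Cl2 would lactonise it to the 5α-(1,3-dithian-2-ylmethyl) 12,6α-olide F12.
- MeI and CaCO3 in aqueous MeCN would unmask the aldehyde to give 11.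

## Further compounds

F1 | step 6 | (11S)-6α-hydroxy-N-methoxy-N-methyl-3-oxoeudesma-1,4-dien-12-amide | O=C1C=C[C@]2(C)CC[C@@H]([C@H](C)C(=O)N(C)OC)[C@H](O)C2=C1C
F2 | step 6 | (11S)-6α-(2-bromo-1-ethoxyethoxy)-N-methoxy-N-methyl-3-oxoeudesma-1,4-dien-12-amide | O=C1C=C[C@]2(C)CC[C@@H]([C@H](C)C(=O)N(C)OC)[C@H](OC(CBr)OCC)C2=C1C
F3 | step 6 | (11S)-2′-ethoxy-6α,2′-epoxy-5α-ethyl-N-methoxy-N-methyl-3-oxoeudesm-1-en-12-amide | CCOC1C[C@]23C(C)C(=O)C=C[C@]2(C)CC[C@@H]([C@H](C)C(=O)N(C)OC)[C@@H]3O1
F4 | step 6 | 1,2-epoxide of F3 | CCOC1C[C@]23C(C)C(=O)C4OC4[C@]2(C)CC[C@@H]([C@H](C)C(=O)N(C)OC)[C@@H]3O1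
F5 | step 6 | (11S)-2′-ethoxy-6α,2′-epoxy-5α-ethyl-1-hydroxy-N-methoxy-N-methyleudesm-2-en-12-amide | CCOC1C[C@]23C(C)C=CC(O)[C@]2(C)CC[C@@H]([C@H](C)C(=O)N(C)OC)[C@@H]3O1
F6 | step 6 | (11S)-2′-ethoxy-6α,2′-epoxy-5α-ethyl-N-methoxy-N-methyl-1-oxoeudesm-2-en-12-amide | CCOC1C[C@]23C(C)C=CC(=O)[C@]2(C)CC[C@@H]([C@H](C)C(=O)N(C)OC)[C@@H]3O1
F0 | step 11 | none | none
F7 | step 4 | (11S)-1α-(triethylsilyloxy)eudesma-2,4-dien-12,6α-olide | CC[Si](CC)(CC)O[C@H]1C=CC(C)=C2[C@H]3OC(=O)[C@@H](C)[C@@H]3CC[C@@]12C
F8 | step 4 | (11S)-6α-hydroxy-N-methoxy-N-methyl-1α-(triethylsilyloxy)eudesma-2,4-dien-12-amide | O[C@@H]1C2=C(C)C=C[C@H](O[Si](CC)(CC)CC)[C@]2(C)CC[C@H]1[C@H](C)C(=O)N(C)OC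
F9 | step 4 | (11S)-6α-(2-bromo-1-ethoxyethoxy)-N-methoxy-N-methyl-1α-(triethylsilyloxy)eudesma-2,4-dien-12-amide | CCOC(CBr)O[C@@H]1C2=C(C)C=C[C@H](O[Si](CC)(CC)CC)[C@]2(C)CC[C@H]1[C@H](C)C(=O)N(C)OC
F10 | step 4 | (11S)-6α-(2-bromo-1-ethoxyethoxy)-1α-hydroxy-N-methoxy-N-methyleudesma-2,4-dien-12-amide | CCOC(CBr)O[C@@H]1C2=C(C)C=C[C@H](O)[C@]2(C)CC[C@H]1[C@H](C)C(=O)N(C)OC
F11 | step 7 | (11S)-5α-(1,3-dithian-2-ylmethyl)-6α-hydroxy-N-methoxy-N-methyl-1-oxoeudesm-3-en-12-amide | C1CSC(SC1)C[C@]23C(C)=CCC(=O)[C@]2(C)CC[C@@H]([C@H](C)C(=O)N(C)OC)[C@@H]3O
F12 | step 7 | (11S)-5α-(1,3-dithian-2-ylmethyl)-1-oxoeudesm-3-en-12,6α-olide | C1CSC(SC1)C[C@]12C(C)=CCC(=O)[C@]1(C)CC[C@H]1[C@H](C)C(=O)O[C@@H]12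
A1 | alternative 1 | 1-oxoeudesma-2,4-dien-12,6-olide | O=C1O[C@@H]2C3=C(C)C=CC(=O)[C@]3(C)CC[C@H]2[C@@H]1C
A2 | alternative 1 | 5-(3-hydroxy-2,6-dimethylphenyl)-4-(2-iodoethyl)-3-methyloxolan-2-one | Cc1ccc(O)c(C)c1[C@H]1OC(=O)[C@@H](C)[C@@H]1CCI
A3 | alternative 2 | C1-nitro tetracycle, 17 with a nitro group and hydrogen at C1 in place of the carbonyl oxygen | C=C(CCC=C(C)C)[C@@H]1C[C@]23C(C)=C[C@H]1[C@@H]([N+](=O)[O-])[C@]2(C)CC[C@H]1[C@H](C)C(=O)O[C@@H]13
A4 | alternative 2 | cyclohexa-1,3-diene lactone with tethered (E)-nitroalkene | C=C(CCC=C(C)C)[C@@H]1CC(=C(C)C=C1)[C@H]1OC(=O)[C@@H](C)[C@@H]1CC/C(C)=C/[N+](=O)[O-]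
A5 | alternative 3 | 1-hydroxyeudesm-3-en-12,6-olide | O[C@@H]1CC=C(C)[C@H]2[C@@]1(C)CC[C@H]1[C@H](C)C(=O)O[C@@H]12
A6 | alternative 3 | 1,10-epoxygermacr-4-en-12,6-olide | C[C@]12O[C@@H]1CC/C(C)=C/[C@H]1OC(=O)[C@@H](C)[C@@H]1CC2
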